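**Retrosynthetic overview**

1. Target 15 ⇒ cyclobutane-1,3-dicarboxylic acid 11 plus two molecules of 5,6-dihydropyridin-2(1H)-one 13, by cleaving the two exocyclic imide N–C(=O) bonds; the lactam rings are bought intact.
2. Cyclobutane diester 10 ⇒ NH-pyrrolidine 7 by re-inserting a nitrogen atom into ring bond C1–C4. The strategy rests on this bond: C1 carries a carbonyl group and C4 a trimethoxyphenyl group on the same ring face, and these two carbons are C2 and C5, the carbons flanking nitrogen, of a 2,5-cis 3,5-diarylpyrrolidine-2,4-dicarboxylate.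
3. Pyrrolidine 7 ⇒ glycinate aldimine 6 (C2–N–C5) plus (Z)-cinnamate 4 (C3–C4) by exo [3+2] cycloaddition; all four stereocentres are set here, on the five-membered ring.
4. Both 4 and 6 come from 3,4,5-trimethoxybenzaldehyde 1. Ring order: pyrrolidine (step 3), then cyclobutane by contraction (step 4); the two lactam rings are attached last (step 7).

Key step: step 4

Assumption: 15 is the centrosymmetric (achiral, meso) head-to-tail dimer, so 7, 8 and 9 are carried as racemates and no enantiocontrol is needed; their SMILES show one enantiomer. Cyclobutane numbering used below: C1 (carbonyl), C2 (aryl), C3 (carbonyl), C4 (aryl), with C1–C4 and C2–C3 the cis edges; pyrrolidine C2, C3, C4, C5 become cyclobutane C1, C2, C3, C4.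

**Route**

Step 1
Reactants: 1 3,4,5-trimethoxybenzaldehyde; 2 methyl 2-[bis(2,2,2-trifluoroethoxy)phosphoryl]acetate
Product: 4 methyl (Z)-3-(3,4,5-trimethoxyphenyl)prop-2-enoate, via potassium phosphonate carbanion 3 (not isolated)
Conditions: KN(SiMe3)2, 18-crown-6, THF, −78 °C
Reagents that add atoms: none
Why: Still–Gennari variant of the Horner–Wadsworth–Emmons olefination: with the electron-poor trifluoroethyl phosphonate and a crown-ether-separated potassium counter-ion the syn adduct eliminates faster than it reverts, so the kinetic Z-alkene is expected from an aromatic aldehyde; no stereocentre is formed.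

Step 2
Reactants: 1 3,4,5-trimethoxybenzaldehyde; 5 glycine methyl ester hydrochloride
Product: 6 methyl (E)-N-(3,4,5-trimethoxybenzylidene)glycinate
Conditions: Et3N, MgSO4, CH2Cl2, rt
Reagents that add atoms: none
Why: Imine condensation: Et3N frees the amine of 5, which condenses with the aldehyde while MgSO4 takes up the water, and the aldimine forms as the more stable E isomer.

Step 3
Reactants: 4 methyl (Z)-3-(3,4,5-trimethoxyphenyl)prop-2-enoate; 6 methyl (E)-N-(3,4,5-trimethoxybenzylidene)glycinate
Product: 7 dimethyl rac-(2S,3R,4R,5R)-3,5-bis(3,4,5-trimethoxyphenyl)pyrrolidine-2,4-dicarboxylate (2,5-cis; 3,4-cis; 2,3-trans; 4,5-trans)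
Conditions: Cu(CH3CN)4PF6 (10 mol%), rac-BINAP (11 mol%), Et3N (20 mol%), THF, 0 °C to rt
Reagents that add atoms: none
Why: Copper-catalysed 1,3-dipolar cycloaddition of an azomethine ylide: deprotonation of the N,O-chelated imine on monovalent copper gives a W-shaped metallo-ylide that fixes the 2,5-cis relation, its nucleophilic α-carbon bonds to the β-(aryl) carbon of the acrylate so that aryl ends at C3 and ester at C4, suprafacial addition carries the Z geometry into the 3,4-cis relation, and exo approach, favoured with copper–bisphosphine catalysts because a Z-alkene in the endo mode would push both its ester and its aryl group against the ligand, places these two groups on the face opposite to the C2 ester and C5 aryl (2,3-trans, 4,5-trans).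

Step 4
Reactants: 7 dimethyl rac-(2S,3R,4R,5R)-3,5-bis(3,4,5-trimethoxyphenyl)pyrrolidine-2,4-dicarboxylate
Product: 10 dimethyl 2,4-bis(3,4,5-trimethoxyphenyl)cyclobutane-1,3-dicarboxylate (1,4-cis; 2,3-cis; 1,2-trans; 3,4-trans; meso), via 1,1-diazene 8 (not isolated), via singlet 1,4-biradical 9 (not isolated)
Conditions: PhI(OH)OTs (2.5 equiv), H2NCO2NH4 (8 equiv), CF3CH2OH, 80 °C
Reagents that add atoms: none
Why: PhI(OH)OTs and ammonia released from the carbamate form an iodonitrene that aminates the ring nitrogen of 7 electrophilically, a second equivalent of the trivalent-iodine reagent oxidises the N-amino compound to the 1,1-diazene 8, and 8 expels dinitrogen to leave the singlet 1,4-biradical 9, benzylic at the former C5 and ester-stabilised at the former C2. The closest known reaction type is the iodonitrene-mediated contraction of 2,5-disubstituted NH-pyrrolidines to cyclobutanes, a one-flask form of the classical oxidation of N-aminopyrrolidines through 1,1-diazenes. The four-membered ring closes by direct coupling of the two radical termini, which forms the C1–C4 bond. No new stereocentre is created: cyclobutane C2 and C3 pass through untouched, and C1 and C4 keep the 2,5-cis relation of 7 because the singlet pair should collapse faster than either radical centre rotates, which puts the C1 ester cis to the C4 aryl group as the target requires. The step needs coupling to outrun β-scission of the C2–C3 bond into two cinnamate molecules, and needs the oxidant to spare the electron-rich trimethoxyphenyl rings. The short lifetime of the singlet biradical and the excess ammonia, which should consume the iodine reagent as iodonitrene before it attacks the arenes, work in that direction.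

Step 5
Reactants: 10 dimethyl 2,4-bis(3,4,5-trimethoxyphenyl)cyclobutane-1,3-dicarboxylate
Product: 11 2,4-bis(3,4,5-trimethoxyphenyl)cyclobutane-1,3-dicarboxylic acid (1,4-cis; 2,3-cis; 1,2-trans; 3,4-trans; meso)
Conditions: LiOH·H2O, THF/MeOH/H2O, rt; then 1 M HCl
Reagents that add atoms: lithium hydroxide, [Li+].[OH-] (the hydroxide oxygen ends in each CO2H)
Why: Saponification of the two methyl esters at room temperature: acyl substitution by hydroxide is much faster than α-deprotonation, and each carboxylate once formed resists enolisation, so the four ring stereocentres should be kept.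

Step 6
Reactants: 11 2,4-bis(3,4,5-trimethoxyphenyl)cyclobutane-1,3-dicarboxylic acid
Product: 12 2,4-bis(3,4,5-trimethoxyphenyl)cyclobutane-1,3-dicarbonyl dichloride (1,4-cis; 2,3-cis; 1,2-trans; 3,4-trans; meso), used crude after evaporation
Conditions: (COCl)2, DMF (cat.), CH2Cl2, 0 °C to rt
Reagents that add atoms: oxalyl chloride, O=C(Cl)C(=O)Cl
Why: Vilsmeier-type activation with oxalyl chloride and catalytic DMF converts both acids to acid chlorides without base, so no ketene can form and the α-stereocentres should not epimerise; the aryl methyl ethers are inert.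

Step 7
Reactants: 12 2,4-bis(3,4,5-trimethoxyphenyl)cyclobutane-1,3-dicarbonyl dichloride; 13 5,6-dihydropyridin-2(1H)-one (2.2 equiv)
Product: 15 piplartine-dimer A, via N-lithio-5,6-dihydropyridin-2(1H)-one 14 (not isolated)
Conditions: 13, LiN(SiMe3)2, THF, −78 °C; then 12, THF, −78 °C
Reagents that add atoms: none
Why: Double N-acylation of a lactam anion by an acid chloride (imide formation): the lithium amide of 13 is N-nucleophilic and acylation is fast at −78 °C, which should suppress ketene formation from 12 and conjugate addition to the enone, so the ring configuration is carried into the target unchanged.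

**Compound list**

1 | 3,4,5-trimethoxybenzaldehyde | COc1cc(C=O)cc(OC)c1OC | starting material
2 | methyl 2-[bis(2,2,2-trifluoroethoxy)phosphoryl]acetate | COC(=O)CP(=O)(OCC(F)(F)F)OCC(F)(F)F | starting material
3 | potassium salt of the carbanion of 2 | COC(=O)[CH-]P(=O)(OCC(F)(F)F)OCC(F)(F)F.[K+] | intermediate
4 | methyl (Z)-3-(3,4,5-trimethoxyphenyl)prop-2-enoate | COC(=O)/C=C\c1cc(OC)c(OC)c(OC)c1 | intermediate
5 | glycine methyl ester hydrochloride | COC(=O)CN.Cl | starting material
6 | methyl (E)-N-(3,4,5-trimethoxybenzylidene)glycinate | COC(=O)C/N=C/c1cc(OC)c(OC)c(OC)c1 | intermediate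
7 | dimethyl rac-(2S,3R,4R,5R)-3,5-bis(3,4,5-trimethoxyphenyl)pyrrolidine-2,4-dicarboxylate (2,5-cis; 3,4-cis; 2,3-trans; 4,5-trans; racemate, one enantiomer drawn) | COc1cc([C@H]2[C@H](C(=O)OC)[C@H](c3cc(OC)c(OC)c(OC)c3)[C@H](N2)C(=O)OC)cc(OC)c1OC | intermediate
8 | 1,1-diazene (isodiazene) of 7, configuration of 7 (racemate, one enantiomer drawn) | COc1cc([C@H]2[C@H](C(=O)OC)[C@H](c3cc(OC)c(OC)c(OC)c3)[C@H]([N+]2=[N-])C(=O)OC)cc(OC)c1OC | intermediate
9 | singlet 1,4-biradical, dimethyl 2,4-bis(3,4,5-trimethoxyphenyl)butane-1,4-diyl-1,3-dicarboxylate skeleton with the two inner stereocentres of 7 (racemate, one enantiomer drawn) | COc1cc([CH][C@H](C(=O)OC)[C@H](c2cc(OC)c(OC)c(OC)c2)[CH]C(=O)OC)cc(OC)c1OC | intermediate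
10 | dimethyl 2,4-bis(3,4,5-trimethoxyphenyl)cyclobutane-1,3-dicarboxylate (1,4-cis; 2,3-cis; 1,2-trans; 3,4-trans; meso) | COc1cc([C@H]2[C@H](C(=O)OC)[C@H](c3cc(OC)c(OC)c(OC)c3)[C@H]2C(=O)OC)cc(OC)c1OC | intermediate
11 | 2,4-bis(3,4,5-trimethoxyphenyl)cyclobutane-1,3-dicarboxylic acid (same relative configuration, meso) | COc1cc([C@H]2[C@H](C(=O)O)[C@H](c3cc(OC)c(OC)c(OC)c3)[C@H]2C(=O)O)cc(OC)c1OC | intermediate
12 | 2,4-bis(3,4,5-trimethoxyphenyl)cyclobutane-1,3-dicarbonyl dichloride (same relative configuration, meso) | COc1cc([C@H]2[C@H](C(=O)Cl)[C@H](c3cc(OC)c(OC)c(OC)c3)[C@H]2C(=O)Cl)cc(OC)c1OC | intermediate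
13 | 5,6-dihydropyridin-2(1H)-one | O=C1C=CCCN1 | starting material
14 | N-lithio-5,6-dihydropyridin-2(1H)-one | [Li]N1CCC=CC1=O | intermediate
15 | piplartine-dimer A | COc1cc([C@H]2[C@H](C(=O)N3CCC=CC3=O)[C@H](c3cc(OC)c(OC)c(OC)c3)[C@H]2C(=O)N2CCC=CC2=O)cc(OC)c1OC | target

**Step count**

Total steps: 7. Longest linear sequence: 6 steps (1 → 4 → 7 → 10 → 11 → 12 → 15; the imine branch through step 2 is equally long).

**Steps most likely to fail**

1. Step 4. The 1,4-biradical may fragment across the central C2–C3 bond into two cinnamate molecules faster than it couples, and the iodine oxidant may attack the electron-rich trimethoxyphenyl rings before it is converted into the iodonitrene. Fallback, from 7 back to 10: the nitrogen–nitrogen bond is built and oxidised in separate operations without a hypervalent iodine reagent. Nitrosation of 7 with tert-butyl nitrite in CH2Cl2 should give dimethyl 1-nitroso-3,5-bis(3,4,5-trimethoxyphenyl)pyrrolidine-2,4-dicarboxylate F1. Reduction with Zn dust in acetic acid should give dimethyl 1-amino-3,5-bis(3,4,5-trimethoxyphenyl)pyrrolidine-2,4-dicarboxylate F2. Oxidation of F2 with yellow HgO in CH2Cl2 at or below room temperature (the classical N-aminopyrrolidine route) generates the same 1,1-diazene 8, which loses dinitrogen and rejoins the route at 10. The lower temperature of diazene formation should also favour coupling over scission.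

2. Step 3. The alkene geometry may be lost through a stepwise conjugate addition–Mannich pathway, and the exo preference may be incomplete, both made worse by the low reactivity of a β-aryl acrylate. Fallback, from 4 and 6 back to 7: the C3/C5 trans-diaryl relation is set by an endo cycloaddition of the E-alkene and C4 is then corrected by equilibration. Isomerisation of 4 with catalytic iodine (or ordinary Horner–Wadsworth–Emmons olefination of 1) gives methyl (E)-3-(3,4,5-trimethoxyphenyl)prop-2-enoate F3. Endo-selective cycloaddition of F3 with 6 under AgOAc/DBU (or LiBr/DBU) in THF should give dimethyl rac-(2S,3R,4S,5R)-3,5-bis(3,4,5-trimethoxyphenyl)pyrrolidine-2,4-dicarboxylate F4, the 2,4,5-cis, 3-trans isomer that differs from 7 only at C4. Treatment of F4 with NaOMe in MeOH equilibrates the ester-bearing C4, while C2 already holds its preferred position trans to the C3 aryl group. A mixture of the two C4 epimers is expected, from which 7 is separated and F4 is resubmitted.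

3. Step 7. The basic lactam anion may dehydrochlorinate 12 to a ketene, which would scramble the α-stereocentres, or the second acylation may stall at the hindered mono-imide. Fallback, from 13 and 12 back to 15: the acylation is run without a strong base. Silylation of 13 with Me3SiCl/Et3N gives 1-(trimethylsilyl)-5,6-dihydropyridin-2(1H)-one F5, and warming F5 (2.2 equiv) with 12 in toluene should give 15 directly by N-acylation with loss of chlorotrimethylsilane.

**Further compounds**

F1 | step 4 | dimethyl 1-nitroso-3,5-bis(3,4,5-trimethoxyphenyl)pyrrolidine-2,4-dicarboxylate (configuration of 7, racemate) | COc1cc([C@H]2[C@H](C(=O)OC)[C@H](c3cc(OC)c(OC)c(OC)c3)[C@H](N2N=O)C(=O)OC)cc(OC)c1OC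
F2 | step 4 | dimethyl 1-amino-3,5-bis(3,4,5-trimethoxyphenyl)pyrrolidine-2,4-dicarboxylate (configuration of 7, racemate) | COc1cc([C@H]2[C@H](C(=O)OC)[C@H](c3cc(OC)c(OC)c(OC)c3)[C@H](N2N)C(=O)OC)cc(OC)c1OC
F3 | step 3 | methyl (E)-3-(3,4,5-trimethoxyphenyl)prop-2-enoate | COC(=O)/C=C/c1cc(OC)c(OC)c(OC)c1
F4 | step 3 | dimethyl rac-(2S,3R,4S,5R)-3,5-bis(3,4,5-trimethoxyphenyl)pyrrolidine-2,4-dicarboxylate (2,4,5-cis, 3-trans; C4 epimer of 7) | COc1cc([C@H]2[C@@H](C(=O)OC)[C@H](c3cc(OC)c(OC)c(OC)c3)[C@H](N2)C(=O)OC)cc(OC)c1OC
F5 | step 7 | 1-(trimethylsilyl)-5,6-dihydropyridin-2(1H)-one | C[Si](C)(C)N1CCC=CC1=O
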